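**Plan**

- Retrosynthesis: both 2,2-dimethylpyran rings are opened at the bond from the arene carbon C8 (C8') to the pyran CH, which leads back to the bis(1,1-dimethylpropargyl) ether of a 6,6'-dibromo-7,7'-dihydroxy dimer; the cyclobutane bonds C4–C3' and C4'–C3 are then cut to two molecules of 7-methoxycoumarin.
- Enabling feature: each arene carries the pyran oxygen O7 on C7 beside the free carbon C8, and the pyran ring O7–C(CH3)2–CH=CH–C8 is the retron of an aryl 1,1-dimethylpropargyl ether, which a [3,3] shift, a hydrogen shift and a 6π ring closure turn into that ring; a removable bromine on C6 leaves C8 as the only ortho carbon that can react.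
- Forward: the cyclobutane comes first (lattice-controlled [2+2] photodimerisation of two coumarin C3=C4 bonds, the lactone rings being present from the start), then resolution, bromination at C6/C6', O-demethylation, twofold O-propargylation, closure of both pyran rings in one operation, and removal of the bromines.
- Stereochemistry: the all-cis, head-to-tail, cis-fused relative configuration of the four cyclobutane centres comes from the solid-state photodimerisation; the absolute configuration comes from resolution of the C2-symmetric dimer on a chiral phase; no later step touches these centres.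

Key step: step 6

Numbering: each half keeps coumarin numbering (O1, C2 carbonyl, C3, C4, C4a, C5 to C8, C8a; primes for the second half); the cyclobutane is C3–C4–C3'–C4'.

Remark: the target is the all-cis (syn) head-to-tail dimer, (3S,4R,3'S,4'R). Its chirality rests only on which phenol is lactonised with which carboxyl, because opening both lactones would give an achiral all-cis diacid (a path by which the unwanted enantiomer of step 2 could be returned to the racemate). After the resolution, therefore, no reagent that could open both lactone rings is used.

**Step 1**
Reactants: 1 7-methoxycoumarin (two molecules)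
Product: 2 racemic syn head-to-tail cyclobutane dimer of 7-methoxycoumarin
Conditions: hν (λ > 300 nm, Pyrex), crystalline powder, 25 °C
Reagents that add atoms: none
Why: Topochemical [2+2] photodimerisation, in which the crystal packing of 1 pairs neighbouring molecules head-to-tail on the same face so that suprafacial addition across the two C3=C4 bonds should set all four centres at once as the all-cis, cis-fused racemate, a mode with direct precedent for crystalline 7-methoxycoumarin.

**Step 2**
Reactants: 2 racemic syn head-to-tail dimer
Product: 3 (3S,4R,3'S,4'R)-7,7'-dimethoxy dimer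
Conditions: preparative HPLC, amylose tris(3,5-dimethylphenylcarbamate) on silica, hexane/i-PrOH, 25 °C
Reagents that add atoms: none
Why: Resolution by chromatography on a chiral stationary phase, which should separate the rigid C2-symmetric bis-lactone enantiomers, the (3S,4R,3'S,4'R) fraction being identified by anomalous-dispersion X-ray analysis of dibromide 4 made from a sample.

**Step 3**
Reactants: 3 (3S,4R,3'S,4'R)-7,7'-dimethoxy dimer
Product: 4 6,6'-dibromo-7,7'-dimethoxy dimer
Conditions: NBS (2.1 equiv), DMF, 25 °C
Reagents that add atoms: N-bromosuccinimide, O=C1CCC(=O)N1Br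
Why: Electrophilic aromatic bromination, which should enter once per arene at C6 because C6 is ortho to the methoxy group, para to the lactone oxygen and unhindered, whereas C8 lies between two oxygens and the carbon para to the methoxy group (C4a) is substituted.

**Step 4**
Reactants: 4 6,6'-dibromo-7,7'-dimethoxy dimer
Product: 5 6,6'-dibromo-7,7'-dihydroxy dimer
Conditions: BBr3, CH2Cl2, −78 to 0 °C; then H2O
Reagents that add atoms: none
Why: Lewis acid cleavage of aryl methyl ethers (bromide attacks the methyl carbon of the boron-bound ether), to which the aryl lactones, the aryl bromides and the cyclobutane are inert and in which no nucleophile able to open a lactone is present.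

**Step 5**
Reactants: 5 6,6'-dibromo-7,7'-dihydroxy dimer; 6 3-chloro-3-methylbut-1-yne (two molecules)
Product: 7 6,6'-dibromo-7,7'-bis(2-methylbut-3-yn-2-yloxy) dimer
Conditions: CuCl2·2H2O (cat.), DBU, MeCN, 0 °C
Reagents that add atoms: none
Why: Copper-catalysed propargylic O-alkylation of a phenol (a copper acetylide ionises to a copper allenylidene that the phenoxide attacks at the tertiary carbon), which should convert both phenols, one molecule of 6 each, into hindered aryl 1,1-dimethylpropargyl ethers at 0 °C with a non-nucleophilic base so that both lactones stay closed.

**Step 6**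
Reactants: 7 6,6'-dibromo-7,7'-bis(2-methylbut-3-yn-2-yloxy) dimer
Product: 10 6,6'-dibromo derivative of the target, via bis(allenylphenol) 8 (not isolated), via bis(o-quinone methide) 9 (not isolated)
Conditions: PhNEt2, 185 °C
Reagents that add atoms: none
Why: Each aryl 1,1-dimethylpropargyl ether of 7 undergoes an aromatic propargyl Claisen rearrangement, a [3,3] sigmatropic shift that joins C8 to the alkyne terminus and breaks O7–C(CH3)2; the 8-allenyl dienone enolises to allenylphenol 8, a 1,5-hydrogen shift from O–H to the central allene carbon gives o-quinone methide 9, and thermal oxa-6π electrocyclisation re-forms the O7–C(CH3)2 bond, so that each pyran ring is closed with C8–CH as the net new bond. The closest known reaction type is the thermal conversion of aryl 1,1-dimethylpropargyl ethers into 2,2-dimethyl-2H-chromenes, which is also known for ethers with one ortho position blocked by halogen. Both six-membered pyran rings close in the same pericyclic mode, [3,3] shift followed by disrotatory 6π ring closure of the cis-dienone, and the two arms of the C2-symmetric substrate react independently. No stereocentre is formed; the four cyclobutane centres are kept because the medium holds no nucleophile that could open the lactones and a cis-fused lactone has no stable trans-fused epimer. The selectivity needed is C8 against C6, which a dihydrocoumarin arene, lacking the C3=C4 conjugation that directs a coumarin to C8, would not show by itself; the bromine on C6 secures it, because a shift to C6 leads to a dienone that cannot enolise and can only revert, and the para carbon C4a is substituted. The gem-dimethyl group lowers the barrier of the [3,3] shift, so that 185 °C should suffice and the bis-lactone core is spared higher temperatures.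

**Step 7**
Reactants: 10 6,6'-dibromo derivative of the target
Product: 11 target, (3S,4R,3'S,4'R) syn head-to-tail cyclobutane dimer of seselin
Conditions: Pd(OAc)2 (cat.), PPh3, HCO2H, Et3N, DMF, 80 °C
Reagents that add atoms: none
Why: Palladium-catalysed transfer hydrogenolysis of aryl bromides with formate (oxidative addition to zerovalent palladium, bromide/formate exchange, loss of CO2, C–H reductive elimination), under which the cis-disubstituted pyran alkenes, which have no allylic hydrogen to isomerise, and the lactones, which a tertiary amine does not attack, should survive.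

**Compound list**

1 | 7-methoxycoumarin (7-methoxy-2H-chromen-2-one) | COc1ccc2ccc(=O)oc2c1 | starting material
2 | racemic syn head-to-tail cyclobutane dimer of 7-methoxycoumarin, all-cis, cyclobutane bonds C3–C4, C4–C3', C3'–C4', C4'–C3 (racemate; the SMILES shows the (3S,4R,3'S,4'R) enantiomer) | COc1ccc2c(c1)OC(=O)[C@H]1[C@@H]2[C@H]2C(=O)Oc3cc(OC)ccc3[C@H]21 | intermediate
3 | (3S,4R,3'S,4'R)-7,7'-dimethoxy syn head-to-tail coumarin dimer (single enantiomer of 2) | COc1ccc2c(c1)OC(=O)[C@H]1[C@@H]2[C@H]2C(=O)Oc3cc(OC)ccc3[C@H]21 | intermediate
4 | (3S,4R,3'S,4'R)-6,6'-dibromo-7,7'-dimethoxy syn head-to-tail coumarin dimer | COc1c(Br)cc2c(c1)OC(=O)[C@H]1[C@@H]2[C@H]2C(=O)Oc3cc(OC)c(Br)cc3[C@H]21 | intermediate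
5 | (3S,4R,3'S,4'R)-6,6'-dibromo-7,7'-dihydroxy syn head-to-tail coumarin dimer | Oc1c(Br)cc2c(c1)OC(=O)[C@H]1[C@@H]2[C@H]2C(=O)Oc3cc(O)c(Br)cc3[C@H]21 | intermediate
6 | 3-chloro-3-methylbut-1-yne | CC(C)(Cl)C#C | starting material
7 | (3S,4R,3'S,4'R)-6,6'-dibromo-7,7'-bis(2-methylbut-3-yn-2-yloxy) syn head-to-tail coumarin dimer | C#CC(C)(C)Oc1c(Br)cc2c(c1)OC(=O)[C@H]1[C@@H]2[C@H]2C(=O)Oc3cc(OC(C)(C)C#C)c(Br)cc3[C@H]21 | intermediate
8 | (3S,4R,3'S,4'R)-6,6'-dibromo-7,7'-dihydroxy-8,8'-bis(3-methylbuta-1,2-dienyl) dimer (bis-allenylphenol, not isolated) | Oc1c(Br)cc2c(c1C=C=C(C)C)OC(=O)[C@H]1[C@@H]2[C@H]2C(=O)Oc3c(C=C=C(C)C)c(O)c(Br)cc3[C@H]21 | intermediate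
9 | (3S,4R,3'S,4'R)-6,6'-dibromo-8,8'-bis(3-methylbut-2-enylidene)-7,7'-dioxo dimer (bis-o-quinone methide, arenes dearomatised, not isolated) | O=C1C(Br)=CC2=C(C1=CC=C(C)C)OC(=O)[C@H]1[C@@H]2[C@H]2C(=O)OC3=C([C@H]21)C=C(Br)C(=O)C3=CC=C(C)C | intermediate
10 | 6,6'-dibromo derivative of the target (bromine on C6 and C6', the arene carbons ortho to the pyran oxygens), (3S,4R,3'S,4'R) | CC1(C)C=Cc2c(c(Br)cc3c2OC(=O)[C@H]2[C@@H]3[C@H]3C(=O)Oc4c5c(c(Br)cc4[C@H]32)OC(C)(C)C=C5)O1 | intermediate
11 | (3S,4R,3'S,4'R) syn head-to-tail cyclobutane dimer of seselin (8,8-dimethyl-2H,8H-pyrano[2,3-f]chromen-2-one), joined C3–C4' and C4–C3' | CC1(C)C=Cc2c(ccc3c2OC(=O)[C@H]2[C@@H]3[C@H]3C(=O)Oc4c5c(ccc4[C@H]32)OC(C)(C)C=C5)O1 | target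

**Step count and risks**

Total step count: 7. Longest linear sequence: 7 steps (1 to 11).

Steps most likely to fail:

1. Step 6. The twofold rearrangement may stall after one arm, or the shift may go to the brominated ortho carbon with loss of bromine, or the core may degrade thermally before both rings have closed. The fallback sets out from 5 and avoids the propargyl ether altogether. Phenol 5 is heated with 3-methylbut-2-enal, PhB(OH)2 and AcOH in toluene with removal of water. The boronic acid ties each phenol oxygen and the aldehyde together and delivers the aldehyde carbon to the only free ortho carbon C8, giving the bis(2-phenyl-4H-1,3,2-benzodioxaborin) F1. On further heating F1 fragments to the same bis(o-quinone methide) 9, whose electrocyclisation should give 10, where the route is rejoined; step 5 and compound 7 are bypassed.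

2. Step 7. The palladium hydride formed from formate may reduce the pyran double bonds, or the arylpalladium intermediate may add to a pyran alkene of a second molecule. The fallback sets out from 10 and replaces the organometallic hydrogenolysis by a radical chain reduction (Bu3SnH, AIBN, benzene, 80 °C). Here a stannyl radical abstracts bromine and the aryl radical takes hydrogen from the stannane faster than it can find an alkene, and the route is rejoined at 11. This fallback makes no compound outside the list (F0).

3. Step 3. Regiocontrol may be lost to C8, more than one bromine may enter per arene, or the only moderately activated ring may react sluggishly. The fallback sets out from 3 and reverses the order of steps 3 and 4. Demethylation with BBr3 in CH2Cl2 gives the (3S,4R,3'S,4'R)-7,7'-dihydroxy dimer F2. The free phenol is then brominated with NBS and catalytic i-Pr2NH in CH2Cl2 at 0 °C, where the N-bromoamine is held by the phenolic O–H and delivered to the less hindered ortho carbon C6. The route is rejoined at 5.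

**Further compounds**

F1 | step 6 | bis(2-phenyl-4H-1,3,2-benzodioxaborin) of 5, each arene bridged O7–B(Ph)–O–CH(CH=C(CH3)2)–C8, cyclobutane centres (3S,4R,3'S,4'R), the two new benzylic centres not controlled | B1(c2ccccc2)Oc2c(Br)cc3c(c2C(C=C(C)C)O1)OC(=O)[C@H]1[C@@H]3[C@H]3C(=O)Oc4c5c(c(Br)cc4[C@H]31)OB(c4ccccc4)OC5C=C(C)C
F0 | step 7 | none | none
F2 | step 3 | (3S,4R,3'S,4'R)-7,7'-dihydroxy syn head-to-tail coumarin dimer | Oc1ccc2c(c1)OC(=O)[C@H]1[C@@H]2[C@H]2C(=O)Oc3cc(O)ccc3[C@H]21
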